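## Retrosynthetic overview
1. 9 ⇒ 8 ⇒ 7: the C6 benzoate goes on last. The C2 acetate is installed with inversion (Mitsunobu) on the allylic alcohol.
2. 7 ⇒ 5 ⇒ 4: C2–OH and C3=C4 come from a Wharton transposition of the C2–C3 oxirane and C4 ketone. C5–OBz and C6–OH come from a catalyst-controlled benzoate opening of one of the two mirror-related oxiranes of meso 4.
3. 4 ⇒ 3 (key step): both oxiranes close in one operation on the two enone C=C bonds of an achiral p-quinol, on the face of its tertiary OH.
4. 3 ⇒ 2 ⇒ 1: hydroxylative dearomatisation of 4-hydroxybenzyl acetate. All seven skeletal carbons come from 4-hydroxybenzyl alcohol.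
5. Ring order: the carbocycle is the ring of 1 (dearomatised in step 2). The two oxiranes form together in step 3 and are both consumed in step 4.

Convention: locants C1–C7 are those of the target throughout. C1 carries OH and C7H2OAc, C2 is CHOAc, C3=C4 is the alkene, and C5 and C6 are CHOBz. The α face is that of the tertiary OH and the β face is that of C7.

Step 4 uses a chiral cobalt catalyst, as whichever enantiomer opens the C5–C6 oxirane of 4. A trial run settles the choice.

## Route

Step 1
Reactants: 1 4-hydroxybenzyl alcohol
Product: 2 4-hydroxybenzyl acetate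
Conditions: vinyl acetate (3 equiv), immobilised Candida antarctica lipase B, t-BuOMe, 30 °C
Reagents that add atoms: vinyl acetate, C=COC(C)=O
Why: Lipase-catalysed transesterification acylates only the primary benzylic OH because the phenol is not accepted as a nucleophile, and the enol leaving group tautomerises to acetaldehyde, which makes the transfer irreversible; no stereocentre is formed.

Step 2
Reactants: 2 4-hydroxybenzyl acetate
Product: 3 (1-hydroxy-4-oxocyclohexa-2,5-dien-1-yl)methyl acetate (achiral p-quinol)
Conditions: PhI(OAc)2 (1.1 equiv), MeCN–H2O 3:1, 0 °C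
Reagents that add atoms: water, O
Why: In this hypervalent-iodine hydroxylative phenol dearomatisation, the aryloxy-iodane loses PhI and water captures the para carbon, giving the 4,4-disubstituted cyclohexadienone whose C1 is still prochiral because its two enone arms are identical.

Step 3
Reactants: 3 p-quinol
Product: 4 meso-(6-hydroxy-2-oxo-4,8-dioxatricyclo[5.1.0.0^3,5]octan-6-yl)methyl acetate (2α,3α:5α,6α-bis-oxirane; both oxirane oxygens cis to the tertiary OH)
Conditions: t-BuOOH (5.5 M in decane, 3 equiv), DBU (0.3 equiv), CH2Cl2, −20 to 0 °C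
Reagents that add atoms: tert-butyl hydroperoxide, CC(C)(C)OO
Why: In this twofold Weitz–Scheffer nucleophilic epoxidation, t-BuOO− adds to each enone β-carbon from the face of the tertiary OH (hydrogen bond to the incoming peroxide plus the stereoelectronic preference for attack syn to C–O) and each enolate closes on the O–O bond, so two oxirane rings and the configuration of C2, C3, C5 and C6 relative to C1 are set at once as a single meso compound.

Step 4
Reactants: 4 meso bis-oxirane ketone
Product: 7 [(1R,2R,5R,6S)-5-(benzoyloxy)-1,2,6-trihydroxycyclohex-3-en-1-yl]methyl acetate (2α-OH, 5β-OBz, 6α-OH), via hydroxy benzoate 5 (not isolated), via hydrazone 6 (not isolated)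
Conditions: i) PhCO2H (1.0 equiv), [N,N'-bis(3,5-di-tert-butylsalicylidene)-trans-cyclohexane-1,2-diaminato]cobalt benzoate, Co(C36H52N2O2)(O2CPh) (5 mol %, enantiomer giving 5), i-Pr2NEt (1 equiv), t-BuOMe, 0 °C; ii) solvent switch to MeOH, N2H4·H2O (2 equiv), AcOH (2 equiv), 0 °C
Reagents that add atoms: benzoic acid, OC(=O)c1ccccc1
Why: Proposed new method: one trivalent cobalt centre binds an oxirane oxygen (helped by the cis tertiary OH) while a second cobalt benzoate delivers PhCO2− anti at C5 (the carbon α to the ketone, where SN2 is fastest, and the distal carbon of a 2,3-epoxy alcohol), so the chiral salen pocket chooses between the two enantiotopic oxiranes and fixes C1, C5 (β-OBz by inversion) and C6 (α-OH), with any mis-opened antipode removed faster by a second opening to a meso bis-benzoate; the closest known reaction type is the cobalt–salen asymmetric ring opening of meso epoxides with benzoic acid, and the labile β-hydroxy ketone 5 is taken on at once in a Wharton transposition, in which hydrazone 6 expels the strained C3–O bond rather than the C5 benzoate and loses N2, giving C3=C4 and keeping the C2–O bond (2α-OH).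

Step 5
Reactants: 7 triol monobenzoate
Product: 8 [(1S,2S,5R,6S)-2-(acetyloxy)-5-(benzoyloxy)-1,6-dihydroxycyclohex-3-en-1-yl]methyl acetate (2β-OAc)
Conditions: AcOH (1.2 equiv), PPh3 (1.2 equiv), DIAD (1.2 equiv), toluene–THF, −10 °C to rt
Reagents that add atoms: acetic acid, CC(=O)O
Why: In this Mitsunobu reaction the allylic, less hindered C2–OH is activated in preference to C6–OH (the same site selectivity seen for the allylic OH of shikimates) and acetate displaces it by SN2 with inversion, setting C2 as the 2β-acetate trans to the tertiary OH, while that OH lies cis to the leaving group and so cannot close an oxirane.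

Step 6
Reactants: 8 diol
Product: 9 [(1R,2S,5R,6S)-2-(acetyloxy)-5,6-bis(benzoyloxy)-1-hydroxycyclohex-3-en-1-yl]methyl acetate (target)
Conditions: BzCl (1.3 equiv), pyridine, CH2Cl2, 0 °C
Reagents that add atoms: benzoyl chloride, O=C(Cl)c1ccccc1
Why: Pyridine-mediated O-benzoylation (nucleophilic acyl substitution) takes the only secondary OH (C6) and leaves the hindered tertiary C1–OH free in the absence of DMAP; no stereocentre is touched.

## Compound list
1 | 4-hydroxybenzyl alcohol | OCc1ccc(O)cc1 | starting material
2 | 4-hydroxybenzyl acetate | CC(=O)OCc1ccc(O)cc1 | intermediate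
3 | (1-hydroxy-4-oxocyclohexa-2,5-dien-1-yl)methyl acetate | CC(=O)OCC1(O)C=CC(=O)C=C1 | intermediate
4 | meso 2α,3α:5α,6α-bis-oxirane of 3 (oxirane oxygens cis to the tertiary OH) | CC(=O)OC[C@@]1(O)[C@@H]2O[C@@H]2C(=O)[C@@H]3O[C@@H]31 | intermediate
5 | (5β-benzoyloxy-2α,3α-epoxy-1α,6α-dihydroxy-4-oxocyclohexyl)methyl acetate | CC(=O)OC[C@@]1(O)[C@@H]2O[C@@H]2C(=O)[C@@H](OC(=O)c2ccccc2)[C@@H]1O | intermediate
6 | C4 hydrazone of 5 | CC(=O)OC[C@@]1(O)[C@@H]2O[C@@H]2C(=NN)[C@@H](OC(=O)c2ccccc2)[C@@H]1O | intermediate
7 | [(1R,2R,5R,6S)-5-(benzoyloxy)-1,2,6-trihydroxycyclohex-3-en-1-yl]methyl acetate | CC(=O)OC[C@@]1(O)[C@H](O)C=C[C@@H](OC(=O)c2ccccc2)[C@@H]1O | intermediate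
8 | [(1S,2S,5R,6S)-2-(acetyloxy)-5-(benzoyloxy)-1,6-dihydroxycyclohex-3-en-1-yl]methyl acetate | CC(=O)OC[C@@]1(O)[C@@H](OC(C)=O)C=C[C@@H](OC(=O)c2ccccc2)[C@@H]1O | intermediate
9 | [(1R,2S,5R,6S)-2-(acetyloxy)-5,6-bis(benzoyloxy)-1-hydroxycyclohex-3-en-1-yl]methyl acetate | CC(=O)OC[C@@]1(O)[C@@H](OC(C)=O)C=C[C@@H](OC(=O)c2ccccc2)[C@@H]1OC(=O)c1ccccc1 | target

## Step count
Total step count: 6. Longest linear sequence: 6.

## Steps most likely to fail

**Step 4.** The enantiotopic selection on an electron-poor keto-oxirane has no precedent. Compound 5 can dehydrate, and the C5 benzoate sits α to the hydrazone.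

The fallback sets out from 4 and comes back at 9. The Wharton transposition (N2H4·H2O, AcOH, MeOH, 0 °C) is run on the meso ketone itself, which can only give the racemic vinyl oxirane diol F1. This is resolved by catalytic acylative kinetic resolution with (i-PrCO)2O and benzotetramisole of the hand that acylates the unwanted antipode. That antipode leaves as the mirror-image 2-isobutyrate F2, and F1 is recovered enantiopure at slightly over half conversion. C2 of F1, now the only secondary OH, is inverted with AcOH/PPh3/DIAD to the 2β-acetoxy vinyl oxirane F3. The allylic oxirane is then opened at C5 and C6–O capped in one go with (PhCO)2O and catalytic n-Bu4N O2CPh, which gives 9.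

**Step 3.** Under base, the alkoxide of 3 can shift the acetyl group from C7. The freed C7 alkoxide then fragments with loss of formaldehyde, driven by aromatisation.

**Step 5.** Site selectivity between C2–OH and C6–OH may be incomplete, and SN2' attack at C4 may compete at a carbinol next to a quaternary centre.

## Further compounds
F1 | step 4 | (5α,6α-epoxy-1α,2α-dihydroxycyclohex-3-en-1-yl)methyl acetate (first formed as racemate, needed enantiomer drawn) | CC(=O)OC[C@@]1(O)[C@H](O)C=C[C@@H]2O[C@@H]21
F2 | step 4 | 2-isobutyrate of the mirror image of F1 | CC(=O)OC[C@]1(O)[C@@H](OC(=O)C(C)C)C=C[C@H]2O[C@H]21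
F3 | step 4 | (2β-acetoxy-5α,6α-epoxy-1α-hydroxycyclohex-3-en-1-yl)methyl acetate | CC(=O)OC[C@@]1(O)[C@@H](OC(C)=O)C=C[C@@H]2O[C@@H]21
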